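**Plan**

- Retrosynthesis: the two benzyl ethers on ring B are removed last. Before that, the C4–OH and C3–H bonds come from hydroboration of a C3=C4 chromene, and the C6 O‑methyl from a free C6 phenol. The pyran ring is then opened at O1–C2 to a 2‑(2‑arylallyl)‑5,6‑dimethoxy‑1,4‑benzoquinone, which is cut at C4a–C4 (quinone + allylstannane) and at C3–C1′ (Suzuki coupling).
- Enabling feature: ring A carries O1 on C8a and, para to it, the C6 oxygen, flanked by the C7 and C8 methoxy groups. It is therefore a 2,3‑dimethoxyhydroquinone with one oxygen tied to C2. At the quinone level the C4 methylene is doubly activated, and tautomerisation gives the oxatriene O1=C8a–C4a=C4–C3=C2.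
- Forward: ring B is made from 2,3‑dimethoxy‑1,4‑benzoquinone (reductive benzylation, bromination, borylation) and joined to C3 by Suzuki coupling with 2‑bromoallyl alcohol. The C2–C3–C4 chain is attached to ring A by BF3‑mediated allylstannane addition to the same quinone. The pyran ring closes by oxa‑6π electrocyclisation, and the C6 phenol is then methylated.
- Stereochemistry: the target is trans‑(3S,4R). Both centres are set in one reagent‑controlled syn hydroboration–oxidation of C3=C4 (boron to C4, hydrogen to C3) with IpcBH2 from (+)‑α‑pinene.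
- Neutral hydrogenolysis of the two benzyl ethers finishes the synthesis.

Key step: step 7

Remark on numbering: chroman numbering of the target (O1, C2, C3, C4, C4a, C5–C8, C8a) is used for the corresponding atoms throughout. Ring A is the benzo ring and ring B is the aryl group on C3.

Assumption: the facial sense of IpcBH2 in step 9 is assigned by analogy with 1‑phenylcycloalkenes and is to be confirmed on 17 (Mosher esters); if it proves reversed, the reagent from (−)‑α‑pinene is used instead.

**Route**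

Step 1
Reactants: 1 2,3-dimethoxy-1,4-benzoquinone; 2 benzyl bromide
Product: 4 1,4-bis(benzyloxy)-2,3-dimethoxybenzene, via 2,3-dimethoxyhydroquinone 3 (not isolated)
Conditions: Na2S2O4, THF/H2O, rt; extraction under Ar; then BnBr, K2CO3, DMF, 60 °C
Reagents that add atoms: benzyl bromide (compound 2), BrCc1ccccc1
Why: Dithionite reduction of the quinone followed by Williamson etherification of both phenols should give the symmetric bis‑benzyl ether, which is stable to every later step until hydrogenolysis.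

Step 2
Reactants: 4 1,4-bis(benzyloxy)-2,3-dimethoxybenzene
Product: 5 1,4-bis(benzyloxy)-5-bromo-2,3-dimethoxybenzene
Conditions: NBS (1.0 equiv), MeCN, 0 °C → rt, dark
Reagents that add atoms: N-bromosuccinimide, BrN1C(=O)CCC1=O
Why: Electrophilic aromatic bromination should occur once on the tetra‑alkoxy ring, whose two free positions are equivalent by symmetry and far more reactive than the benzyl phenyl rings.

Step 3
Reactants: 5 1,4-bis(benzyloxy)-5-bromo-2,3-dimethoxybenzene
Product: 6 2-[2,5-bis(benzyloxy)-3,4-dimethoxyphenyl]-4,4,5,5-tetramethyl-1,3,2-dioxaborolane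
Conditions: B2pin2, Pd(dppf)Cl2 (3 mol %), KOAc, 1,4-dioxane, 90 °C
Reagents that add atoms: bis(pinacolato)diboron, CC1(C)OB(OC1(C)C)B1OC(C)(C)C(C)(C)O1
Why: Miyaura borylation of the aryl bromide avoids an aryllithium next to benzyl ethers and should give a boronate that can be purified.

Step 4
Reactants: 6 2-[2,5-bis(benzyloxy)-3,4-dimethoxyphenyl]-4,4,5,5-tetramethyl-1,3,2-dioxaborolane; 7 2-bromoprop-2-en-1-ol
Product: 8 2-[2,5-bis(benzyloxy)-3,4-dimethoxyphenyl]prop-2-en-1-ol
Conditions: Pd(PPh3)4 (5 mol %), K2CO3, 1,4-dioxane/H2O (4:1), 85 °C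
Reagents that add atoms: none
Why: Suzuki–Miyaura coupling of the vinyl bromide, which tolerates the free allylic hydroxyl, should form the C3–C1′ bond and deliver the 2‑arylallyl unit in one operation.

Step 5
Reactants: 8 2-[2,5-bis(benzyloxy)-3,4-dimethoxyphenyl]prop-2-en-1-ol
Product: 10 tributyl{2-[2,5-bis(benzyloxy)-3,4-dimethoxyphenyl]prop-2-en-1-yl}stannane, via allylic mesylate 9 (not isolated)
Conditions: MsCl, Et3N, THF, −20 °C; cold filtration under Ar; filtrate added to Bu3SnLi (from Bu3SnH, LDA), THF, −78 → −40 °C; purification on Et3N‑deactivated silica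
Reagents that add atoms: tributylstannyllithium, [Li][Sn](CCCC)(CCCC)CCCC
Why: Mesylation and displacement by the stannyl anion should give the allylstannane, and because the allyl unit is 2‑substituted the SN2 and SN2′ pathways lead to the same product.

Step 6
Reactants: 10 tributyl{2-[2,5-bis(benzyloxy)-3,4-dimethoxyphenyl]prop-2-en-1-yl}stannane; 1 2,3-dimethoxy-1,4-benzoquinone
Product: 12 2-{2-[2,5-bis(benzyloxy)-3,4-dimethoxyphenyl]prop-2-en-1-yl}-5,6-dimethoxycyclohexa-2,5-diene-1,4-dione, via allylhydroquinone 11 (not isolated)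
Conditions: 1 (1.5 equiv), BF3·OEt2 (2 equiv), CH2Cl2, −78 → −40 °C; aq. NaHCO3; then Ag2O, MgSO4, Et2O, rt
Reagents that add atoms: none
Why: Lewis‑acid‑mediated allylstannane addition to the quinone (Naruta‑type allylation) should place the symmetric allyl unit on an unsubstituted ring carbon, the only position from which the adduct can aromatise, and Ag2O then oxidises only the free hydroquinone while the ring‑B ethers stay intact.

Step 7
Reactants: 12 2-{2-[2,5-bis(benzyloxy)-3,4-dimethoxyphenyl]prop-2-en-1-yl}-5,6-dimethoxycyclohexa-2,5-diene-1,4-dione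
Product: 14 3-[2,5-bis(benzyloxy)-3,4-dimethoxyphenyl]-7,8-dimethoxy-2H-chromen-6-ol, via ortho-quinone methide 13 (not isolated)
Conditions: i-Pr2NEt (0.5 equiv), degassed PhMe (0.02 M), 90 °C, Ar, dark
Reagents that add atoms: none
Why: The amine should remove a proton from the C4 methylene, which is γ to the quinone carbonyl that becomes the C6 oxygen and also allylic to C3=C2, and reprotonation on that distal oxygen gives ortho‑quinone methide 13, in which O1=C8a–C4a=C4–C3=C2 is a 1‑oxatriene. Thermal disrotatory oxa‑6π electrocyclisation then forms O1–C2 and closes the pyran ring (a six‑electron pericyclic closure onto the terminal CH2), driven by aromatisation of ring A as the C6 phenol. The closest known reaction type is the base‑ or heat‑induced isomerisation of prenyl‑ and cinnamyl‑1,4‑benzoquinones to 2H‑chromen‑6‑ols (ubiquinone to ubichromenol), applied here to a 2‑arylallyl side chain. No stereocentre is formed. The step needs tautomerisation to be faster than conjugate addition at the free quinone carbon or redox disproportionation, which a hindered non‑nucleophilic amine, high dilution and exclusion of oxygen and light should secure. Only the carbonyl oxygen next to the side chain can reach C2, so the ring size is fixed, and the Z geometry of the exocyclic C4a=C4 bond needed for closure is accessible by reversible tautomerisation.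

Step 8
Reactants: 14 3-[2,5-bis(benzyloxy)-3,4-dimethoxyphenyl]-7,8-dimethoxy-2H-chromen-6-ol
Product: 15 3-[2,5-bis(benzyloxy)-3,4-dimethoxyphenyl]-6,7,8-trimethoxy-2H-chromene
Conditions: MeI, K2CO3, acetone, 50 °C, Ar (14 used directly after step 7)
Reagents that add atoms: methyl iodide, CI
Why: Williamson methylation of the only free phenol should complete the 6,7,8‑trimethoxy pattern of ring A and remove the air‑sensitive hydroquinone monoether.

Step 9
Reactants: 15 3-[2,5-bis(benzyloxy)-3,4-dimethoxyphenyl]-6,7,8-trimethoxy-2H-chromene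
Product: 17 (3S,4R)-3-[2,5-bis(benzyloxy)-3,4-dimethoxyphenyl]-6,7,8-trimethoxy-3,4-dihydro-2H-chromen-4-ol, via isopinocampheyl(chroman-4-yl)borane 16 (not isolated)
Conditions: IpcBH2 [from (+)-α-pinene, C[C@H]1[C@H](B)C[C@@H]2C[C@H]1C2(C)C] (1.5 equiv), THF, −25 → 0 °C; then 3 M NaOH, 30% H2O2, 0 °C → rt
Reagents that add atoms: hydrogen peroxide, OO
Why: In this Brown asymmetric hydroboration–oxidation the borane should add syn across C3=C4 with boron on the less substituted C4 and hydrogen on the aryl‑bearing C3, so oxidation with retention gives the 3,4‑trans alcohol, and the isopinocampheyl group selects the face, the reagent from (+)‑α‑pinene being chosen because it gives (1S,2R)‑trans alcohols from 1‑phenylcycloalkenes, the spatial arrangement that corresponds to (3S,4R) here.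

Step 10
Reactants: 17 (3S,4R)-3-[2,5-bis(benzyloxy)-3,4-dimethoxyphenyl]-6,7,8-trimethoxy-3,4-dihydro-2H-chromen-4-ol
Product: 18 2-[(3S,4R)-4-hydroxy-6,7,8-trimethoxy-3,4-dihydro-2H-chromen-3-yl]-5,6-dimethoxybenzene-1,4-diol (CNP0111047.1)
Conditions: H2 (1 atm), 10% Pd/C, EtOAc, rt; filtration and concentration under Ar
Reagents that add atoms: none
Why: Catalytic hydrogenolysis in a neutral, non‑acidic medium should cleave the two aryl benzyl ethers faster than the C4 benzylic alcohol and avoids the acid that would ionise C4 toward a pterocarpan, so neither stereocentre is touched.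

**Compound list**

1 | 2,3-dimethoxy-1,4-benzoquinone | COC1=C(OC)C(=O)C=CC1=O | starting material
2 | benzyl bromide | BrCc1ccccc1 | starting material
3 | 2,3-dimethoxybenzene-1,4-diol (2,3-dimethoxyhydroquinone) | COc1c(O)ccc(O)c1OC | intermediate (not isolated)
4 | 1,4-bis(benzyloxy)-2,3-dimethoxybenzene | COc1c(OCc2ccccc2)ccc(OCc2ccccc2)c1OC | intermediate
5 | 1,4-bis(benzyloxy)-5-bromo-2,3-dimethoxybenzene | COc1c(OCc2ccccc2)cc(Br)c(OCc2ccccc2)c1OC | intermediate
6 | 2-[2,5-bis(benzyloxy)-3,4-dimethoxyphenyl]-4,4,5,5-tetramethyl-1,3,2-dioxaborolane | COc1c(OCc2ccccc2)cc(B2OC(C)(C)C(C)(C)O2)c(OCc2ccccc2)c1OC | intermediate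
7 | 2-bromoprop-2-en-1-ol (2-bromoallyl alcohol) | OCC(Br)=C | starting material
8 | 2-[2,5-bis(benzyloxy)-3,4-dimethoxyphenyl]prop-2-en-1-ol | C=C(CO)c1cc(OCc2ccccc2)c(OC)c(OC)c1OCc1ccccc1 | intermediate
9 | 2-[2,5-bis(benzyloxy)-3,4-dimethoxyphenyl]prop-2-en-1-yl methanesulfonate | C=C(COS(C)(=O)=O)c1cc(OCc2ccccc2)c(OC)c(OC)c1OCc1ccccc1 | intermediate (not isolated)
10 | tributyl{2-[2,5-bis(benzyloxy)-3,4-dimethoxyphenyl]prop-2-en-1-yl}stannane | C=C(C[Sn](CCCC)(CCCC)CCCC)c1cc(OCc2ccccc2)c(OC)c(OC)c1OCc1ccccc1 | intermediate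
11 | 5-{2-[2,5-bis(benzyloxy)-3,4-dimethoxyphenyl]prop-2-en-1-yl}-2,3-dimethoxybenzene-1,4-diol | C=C(Cc1cc(O)c(OC)c(OC)c1O)c1cc(OCc2ccccc2)c(OC)c(OC)c1OCc1ccccc1 | intermediate (not isolated)
12 | 2-{2-[2,5-bis(benzyloxy)-3,4-dimethoxyphenyl]prop-2-en-1-yl}-5,6-dimethoxycyclohexa-2,5-diene-1,4-dione | C=C(CC1=CC(=O)C(OC)=C(OC)C1=O)c1cc(OCc2ccccc2)c(OC)c(OC)c1OCc1ccccc1 | intermediate (key-step precursor)
13 | (6Z)-6-{2-[2,5-bis(benzyloxy)-3,4-dimethoxyphenyl]prop-2-en-1-ylidene}-4-hydroxy-2,3-dimethoxycyclohexa-2,4-dien-1-one | C=C(c1cc(OCc2ccccc2)c(OC)c(OC)c1OCc1ccccc1)/C=C1/C=C(O)C(OC)=C(OC)C1=O | intermediate (not isolated)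
14 | 3-[2,5-bis(benzyloxy)-3,4-dimethoxyphenyl]-7,8-dimethoxy-2H-chromen-6-ol | COc1c(O)cc2c(c1OC)OCC(c1cc(OCc3ccccc3)c(OC)c(OC)c1OCc1ccccc1)=C2 | intermediate (key-step product)
15 | 3-[2,5-bis(benzyloxy)-3,4-dimethoxyphenyl]-6,7,8-trimethoxy-2H-chromene | COc1cc2c(c(OC)c1OC)OCC(c1cc(OCc3ccccc3)c(OC)c(OC)c1OCc1ccccc1)=C2 | intermediate
16 | {(3S,4R)-3-[2,5-bis(benzyloxy)-3,4-dimethoxyphenyl]-6,7,8-trimethoxychroman-4-yl}[(1R,2S,3R,5R)-isopinocampheyl]borane | C[C@H]1[C@H](B[C@H]3c4cc(OC)c(OC)c(OC)c4OC[C@@H]3c3cc(OCc4ccccc4)c(OC)c(OC)c3OCc3ccccc3)C[C@@H]2C[C@H]1C2(C)C | intermediate (not isolated)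
17 | (3S,4R)-3-[2,5-bis(benzyloxy)-3,4-dimethoxyphenyl]-6,7,8-trimethoxy-3,4-dihydro-2H-chromen-4-ol | COc1cc2c(c(OC)c1OC)OC[C@H](c1cc(OCc3ccccc3)c(OC)c(OC)c1OCc1ccccc1)[C@H]2O | intermediate
18 | 2-[(3S,4R)-4-hydroxy-6,7,8-trimethoxy-3,4-dihydro-2H-chromen-3-yl]-5,6-dimethoxybenzene-1,4-diol | COc1cc2c(c(OC)c1OC)OC[C@H](c1cc(O)c(OC)c(OC)c1O)[C@H]2O | target

**Step count and risks**

Total steps: 10. Longest linear sequence: 10 steps (1 → 4 → 5 → 6 → 8 → 10 → 12 → 14 → 15 → 17 → 18); the second portion of quinone 1 and alcohol 7 enter as purchased materials.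

Steps most likely to fail:

1. Step 7 (quinone to chromenol).
   - What may go wrong: tautomerisation to the ortho‑quinone methide may be outrun by conjugate addition to the free quinone carbon, by redox disproportionation, or by dimerisation of the quinone methide.
   - Fallback: the same oxatriene is generated by dehydrogenation of a phenol instead of tautomerisation of a quinone. It sets out from alcohol 8 by way of its mesylate 9.
   - O‑Alkylation of commercial 2,3,4‑trimethoxyphenol (K2CO3, DMF) would give 1-({2-[2,5-bis(benzyloxy)-3,4-dimethoxyphenyl]prop-2-en-1-yl}oxy)-2,3,4-trimethoxybenzene F1.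
   - Aromatic Claisen rearrangement (PhNEt2, 190 °C) would move the allyl group to the only free ortho carbon and give 6-{2-[2,5-bis(benzyloxy)-3,4-dimethoxyphenyl]prop-2-en-1-yl}-2,3,4-trimethoxyphenol F2.
   - DDQ in dry dioxane would abstract hydride from the benzylic methylene to give (6Z)-6-{2-[2,5-bis(benzyloxy)-3,4-dimethoxyphenyl]prop-2-en-1-ylidene}-2,3,4-trimethoxycyclohexa-2,4-dien-1-one F3. This closes by the same oxa‑6π step and rejoins the route at chromene 15, with the C6 methoxy group already in place.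

2. Step 6 (quinone allylation).
   - What may go wrong: protodestannylation of the acid‑labile 2‑arylallylstannane by the Lewis acid, a second allylation of the product quinone, or a carbonyl adduct that does not rearrange to the C‑allyl hydroquinone.
   - Fallback: the C4a–C4 bond is made by a sigmatropic shift instead of a Lewis‑acid addition. It sets out from alcohol 8 (as mesylate 9) and hydroquinone 3, the latter isolated under argon after dithionite reduction of 1.
   - Mono‑O‑alkylation of an excess of 3 (K2CO3, DMF, Ar) would give 4-({2-[2,5-bis(benzyloxy)-3,4-dimethoxyphenyl]prop-2-en-1-yl}oxy)-2,3-dimethoxyphenol F4.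
   - Thermal aromatic Claisen rearrangement (PhNEt2, 180 °C, Ar) would deliver the allyl group to the free ortho carbon and return to the route at hydroquinone 11, which is oxidised with Ag2O to 12 as in step 6.

3. Step 9 (asymmetric hydroboration).
   - What may go wrong: poor facial selectivity, or sluggish addition of the bulky borane to the trisubstituted, ortho‑substituted stilbene‑type alkene.
   - Fallback: the absolute configuration is set by catalytic ketone reduction instead. It sets out from chromene 15.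
   - BH3·SMe2 in THF would give racemic trans‑[3-aryl-6,7,8-trimethoxychroman-4-yl]borane F5, and NaOH/H2O2 would turn it into racemic trans‑3-[2,5-bis(benzyloxy)-3,4-dimethoxyphenyl]-6,7,8-trimethoxychroman-4-ol F6.
   - Dess–Martin periodinane would give 3-[2,5-bis(benzyloxy)-3,4-dimethoxyphenyl]-6,7,8-trimethoxychroman-4-one F7, whose C3 centre is configurationally labile.
   - Noyori–Ikariya transfer hydrogenation under dynamic kinetic resolution (RuCl[(S,S)-TsDPEN](p-cymene), HCO2H/Et3N) is expected, by analogy with 4‑chromanones and isoflavanones, to give the cis alcohol (3S,4S)-3-[2,5-bis(benzyloxy)-3,4-dimethoxyphenyl]-6,7,8-trimethoxychroman-4-ol F8.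
   - Mitsunobu inversion at C4 (4‑nitrobenzoic acid, PPh3, DIAD, THF) would give (3S,4R)-3-[2,5-bis(benzyloxy)-3,4-dimethoxyphenyl]-6,7,8-trimethoxychroman-4-yl 4-nitrobenzoate F9. Saponification (LiOH, THF/MeOH/H2O) returns to the route at 17.

**Further compounds**

F1 | step 7 | 1-({2-[2,5-bis(benzyloxy)-3,4-dimethoxyphenyl]prop-2-en-1-yl}oxy)-2,3,4-trimethoxybenzene | C=C(COc1ccc(OC)c(OC)c1OC)c1cc(OCc2ccccc2)c(OC)c(OC)c1OCc1ccccc1
F2 | step 7 | 6-{2-[2,5-bis(benzyloxy)-3,4-dimethoxyphenyl]prop-2-en-1-yl}-2,3,4-trimethoxyphenol | C=C(Cc1cc(OC)c(OC)c(OC)c1O)c1cc(OCc2ccccc2)c(OC)c(OC)c1OCc1ccccc1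
F3 | step 7 | (6Z)-6-{2-[2,5-bis(benzyloxy)-3,4-dimethoxyphenyl]prop-2-en-1-ylidene}-2,3,4-trimethoxycyclohexa-2,4-dien-1-one | C=C(c1cc(OCc2ccccc2)c(OC)c(OC)c1OCc1ccccc1)/C=C1/C=C(OC)C(OC)=C(OC)C1=O
F4 | step 6 | 4-({2-[2,5-bis(benzyloxy)-3,4-dimethoxyphenyl]prop-2-en-1-yl}oxy)-2,3-dimethoxyphenol | C=C(COc1ccc(O)c(OC)c1OC)c1cc(OCc2ccccc2)c(OC)c(OC)c1OCc1ccccc1
F5 | step 9 | racemic trans-{3-[2,5-bis(benzyloxy)-3,4-dimethoxyphenyl]-6,7,8-trimethoxychroman-4-yl}borane (one enantiomer drawn) | COc1cc2c(c(OC)c1OC)OC[C@H](c1cc(OCc3ccccc3)c(OC)c(OC)c1OCc1ccccc1)[C@H]2B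
F6 | step 9 | racemic trans-3-[2,5-bis(benzyloxy)-3,4-dimethoxyphenyl]-6,7,8-trimethoxychroman-4-ol (one enantiomer drawn) | COc1cc2c(c(OC)c1OC)OC[C@H](c1cc(OCc3ccccc3)c(OC)c(OC)c1OCc1ccccc1)[C@H]2O
F7 | step 9 | 3-[2,5-bis(benzyloxy)-3,4-dimethoxyphenyl]-6,7,8-trimethoxychroman-4-one (racemic) | COc1cc2c(c(OC)c1OC)OCC(c1cc(OCc3ccccc3)c(OC)c(OC)c1OCc1ccccc1)C2=O
F8 | step 9 | (3S,4S)-3-[2,5-bis(benzyloxy)-3,4-dimethoxyphenyl]-6,7,8-trimethoxychroman-4-ol | COc1cc2c(c(OC)c1OC)OC[C@H](c1cc(OCc3ccccc3)c(OC)c(OC)c1OCc1ccccc1)[C@@H]2O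
F9 | step 9 | (3S,4R)-3-[2,5-bis(benzyloxy)-3,4-dimethoxyphenyl]-6,7,8-trimethoxychroman-4-yl 4-nitrobenzoate | COc1cc2c(c(OC)c1OC)OC[C@H](c1cc(OCc3ccccc3)c(OC)c(OC)c1OCc1ccccc1)[C@H]2OC(=O)c1ccc(cc1)[N+](=O)[O-]
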